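(Readings and results stem from a simulated flask with constants of no real substance.)

0.00558 M h⁻¹ of target is what the red run makes on average over 20.0 h. I call this the supply rate: the target made per hour while solid reagent dissolves into partner. Red is this flask with its catalyst doubled, 10 mol% against 5 mol% on the same starting material, so it stands as the nearest neighbour.

| flask | starting material | second substrate | solid reagent | free catalyst | remark |
|---|---|---|---|---|---|
| violet | 0.70 M | 1 equiv | 2 equiv | 5 mol% | run made earlier |
| ochre | 1.1 M | 1 equiv | 2 equiv | 5 mol% | run made earlier |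
| red | 0.50 M | 1 equiv | 2 equiv | 10 mol% | run made earlier |
| flask | 0.50 M | 1.00 equiv | 2.00 equiv | 5 mol% |  |

| run | time / h | target / % | starting material / % |
|---|---|---|---|
| violet | 1.50 | 1.7 | 94.7 |
| violet | 2.50 | 2.2 | 93.8 |
| violet | 4.00 | 4.2 | 93.6 |
| violet | 8.00 | 6.4 | 90.8 |
| violet | 12.0 | 8.6 | 85.8 |
| violet | 20.0 | 15.0 | 79.1 |
| ochre | 1.33 | 1.3 | 95.2 |
| ochre | 4.00 | 3.2 | 93.7 |
| ochre | 8.00 | 4.6 | 92.2 |
| ochre | 10.0 | 5.3 | 87.1 |
| ochre | 15.0 | 6.8 | 88.5 |
| ochre | 20.0 | 10.7 | 83.5 |
| red | 4.00 | 4.0 | 86.5 |
| red | 8.00 | 8.8 | 81.8 |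
| red | 12.0 | 13.5 | 75.0 |
| red | 15.0 | 16.4 | 73.4 |
| red | 20.0 | 22.3 | 67.1 |

(each reading ± 1 percentage point)

- factor on the rate of making target when 30% of the starting material are converted if free catalyst is charged twice over
- factor on the rate when 30% of the starting material are converted if free catalyst is charged at 25 mol% instead

| Run | Catalyst, of the charge | Missing at the last reading, of the charge | Target per hour |
|---|---|---|---|
| violet | 5 mol% | 5.90% | 0.00525 M h⁻¹ |
| ochre | 5 mol% | 5.80% | 0.00589 M h⁻¹ |
| red | 10 mol% | 10.6% | 0.00558 M h⁻¹ |

In each run the missing share is close to the catalyst charge, so I read catalyst intermediate A as the resting state. From violet to ochre the concentrations of catalyst, starting material and solid reagent all rise 1.57-fold but the hourly rate, as read, only 1.12-fold, so I read the order in these together as near zero. Partner is the concentration I take to set that order: if dissolving is the rate-limiting step, more catalyst intermediate A simply holds partner lower. The flask's catalyst concentration lies below that of each run, so this is an extrapolation. I commit to a factor of 1 for both questions. With bound catalyst counted as converted, target must supply 25.0% of the charge, which takes 22.4 h.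

The forecast gives 1.1 and 1.2, with the words “More catalyst barely helps.”

    starting material + free catalyst ⇌ catalyst intermediate A (K = 500 M⁻¹, k = 0.0320 M⁻¹ s⁻¹)
    partner + catalyst intermediate A → free catalyst + target (k = 0.0620 M⁻¹ s⁻¹)
    second substrate + free catalyst ⇌ catalyst intermediate B (K = 6.10 M⁻¹, k = 0.00310 M⁻¹ s⁻¹)
    partner + catalyst intermediate B → free catalyst + second product (k = 0.0500 M⁻¹ s⁻¹)
    solid reagent ⇌ partner, rate k5*(cs5 - [partner]) while solid is left; crystals form when [partner] > cs5 (solubility = 0.170 M, k = 9.40 × 10⁻⁶ s⁻¹)

The flask gives 1.01 for doubling and 1.01 at 25 mol%. At 10.0 h partner stands at 0.00104 M, far below its solubility of 0.17 M. The flask reaches 30% conversion at 22.7 h, against my 22.4 h. Used once more, 0.00558 M h⁻¹ must furnish 65.0% of the charge to reach 70.0% conversion, which takes 58.3 h, and the flask gets there at 59.2 h.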